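**Plan** (C1 = lactone carbonyl, C13 = lactone carbinol, C15 = side-chain carbinol)
1. Retrosynthesis: the CH2CO2H on C3 goes back to CH2CH2OH. The 14-membered lactone is then cut at C10–C11, because C11(OH)–C10H2–C9(Me)=C8H in the ring is the retron of an allylboration with allylic transposition.
2. The seco compound is a C11 aldehyde that carries a C8 allylboronate (C9(Me)=C10H2). Further cuts are C3–C4 (Stille), the C1–O13 ester, C8–C9 (lithiation–borylation) and C12–C13 (allylation).
3. Forward: the C11–C24 alcohol is esterified with a C1–C3 ynoic acid, stannylcuprated and joined to a C4–C10 allylic chloride. C11 is then unmasked, the ring is closed, the silyl groups are removed and the primary alcohol is oxidised.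
4. Stereochemistry: C15 comes from a Noyori hydrogenation and C13 from a Brown allylation (13,15-anti). The temporary C8 centre comes from sparteine-mediated lithiation–borylation.
5. C11 (11,13-syn) and the E-C8=C9 alkene come from C8 by chirality transfer in the ring closure. E-C5=C6 comes from a trans-hydroalumination, and C2=C3 from a Z-selective stannylcupration followed by a retentive coupling.

Key step: step 20

Remark: methyl 3-oxododecanoate, the TBS ether of but-3-yn-1-ol, but-3-yn-1-ol, isopropenyl-Bpin, (−)-sparteine and (−)-Ipc2B(allyl) are taken as commercial. The CIP descriptor at C13 changes with the substituents along the route, but its spatial arrangement is always that of the target.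

**Step 1**
Reactants: 1 methyl 3-oxododecanoate
Product: 2 methyl (S)-3-hydroxydodecanoate
Conditions: [RuCl(p-cymene)((S)-BINAP)]Cl (0.5 mol %), H2 (10 bar), MeOH, 50 °C
Reagents that add atoms: none
Why: Noyori asymmetric hydrogenation of a β-keto ester, in which the ester carbonyl chelates ruthenium and the (S)-BINAP ligand should direct hydride to the face that gives the (S)-carbinol, the later C15.

**Step 2**
Reactants: 2 methyl (S)-3-hydroxydodecanoate
Product: 3 methyl (S)-3-(tert-butyldimethylsilyloxy)dodecanoate
Conditions: TBSCl, imidazole, DMF, rt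
Reagents that add atoms: TBSCl CC(C)(C)[Si](C)(C)Cl
Why: Imidazole-promoted silylation of a secondary alcohol, which leaves the C–O bond and hence C15 untouched.

**Step 3**
Reactants: 3 methyl (S)-3-(tert-butyldimethylsilyloxy)dodecanoate
Product: 4 (S)-3-(tert-butyldimethylsilyloxy)dodecanal
Conditions: i-Bu2AlH (1.1 equiv), CH2Cl2, −78 °C; aq work-up
Reagents that add atoms: none
Why: Partial ester reduction with i-Bu2AlH, since the tetrahedral aluminium hemiacetal persists at −78 °C and releases the aldehyde only on work-up, without risk to the β-silyloxy centre.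

**Step 4**
Reactants: 4 (S)-3-(tert-butyldimethylsilyloxy)dodecanal
Product: 6 (4S,6S)-6-(tert-butyldimethylsilyloxy)pentadec-1-en-4-ol, via homoallyl diisopinocampheylborinate 5 (not isolated)
Conditions: (−)-Ipc2B(allyl), Et2O, −78 °C; then NaOH, H2O2, 0 °C → rt
Reagents that add atoms: (−)-B-allyldiisopinocampheylborane C=CCB([C@@H]1C[C@@H]2C[C@H]([C@H]1C)C2(C)C)[C@@H]1C[C@@H]2C[C@H]([C@H]1C)C2(C)C
Why: Brown allylation through a closed chair transition state, in which the reagent derived from (+)-α-pinene should attack the Si face of 4 under reagent control and so set C13 anti to C15.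

**Step 5**
Reactants: 6 (4S,6S)-6-(tert-butyldimethylsilyloxy)pentadec-1-en-4-ol
Product: 8 (3S,5S)-5-(tert-butyldimethylsilyloxy)tetradecane-1,3-diol, via hydroxy aldehyde 7 (not isolated)
Conditions: O3, CH2Cl2/MeOH, −78 °C; then NaBH4, −78 → 0 °C
Reagents that add atoms: ozone [O-][O+]=O
Why: Ozonolysis with reductive work-up, the only alkene of 6 being cleaved and the β-hydroxy aldehyde reduced in the flask before it can eliminate.

**Step 6**
Reactants: 8 (3S,5S)-5-(tert-butyldimethylsilyloxy)tetradecane-1,3-diol
Product: 9 (3S,5S)-5-(tert-butyldimethylsilyloxy)-1-(triethylsilyloxy)tetradecan-3-ol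
Conditions: TESCl (1.05 equiv), imidazole, CH2Cl2, −78 → −20 °C
Reagents that add atoms: TESCl CC[Si](CC)(CC)Cl
Why: Sterically controlled monosilylation, the primary C11 hydroxyl reacting far faster with TESCl at low temperature than the flanked secondary C13 hydroxyl.

**Step 7**
Reactants: 10 tert-butyl(but-3-yn-1-yloxy)dimethylsilane
Product: 12 5-(tert-butyldimethylsilyloxy)pent-2-ynoic acid, via lithium acetylide 11 (not isolated)
Conditions: n-BuLi, THF, −78 °C; CO2, −78 → 0 °C; cold aq KHSO4
Reagents that add atoms: carbon dioxide O=C=O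
Why: Carboxylation of a lithium acetylide, a standard route to alk-2-ynoic acids that the primary TBS ether tolerates if the acidification is mild.

**Step 8**
Reactants: 9 (3S,5S)-5-(tert-butyldimethylsilyloxy)-1-(triethylsilyloxy)tetradecan-3-ol; 12 5-(tert-butyldimethylsilyloxy)pent-2-ynoic acid
Product: 13 (3S,5S)-5-(tert-butyldimethylsilyloxy)-1-(triethylsilyloxy)tetradecan-3-yl 5-(tert-butyldimethylsilyloxy)pent-2-ynoate
Conditions: DCC, DMAP (10 mol %), CH2Cl2, −20 → 0 °C
Reagents that add atoms: none
Why: Steglich esterification, which acylates the C13 oxygen with retention because the C13–O bond is not broken, and which is kept cold to suppress addition of DMAP to the ynoate.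

**Step 9**
Reactants: 13 ynoate ester
Product: 14 (3S,5S)-5-(tert-butyldimethylsilyloxy)-1-(triethylsilyloxy)tetradecan-3-yl (Z)-5-(tert-butyldimethylsilyloxy)-3-(trimethylstannyl)pent-2-enoate
Conditions: (Me3Sn)2, MeLi, THF, −20 °C; PhSCu, −20 °C; 13, −78 → −48 °C, 4 h; MeOH, aq NH4Cl
Reagents that add atoms: hexamethylditin C[Sn](C)(C)[Sn](C)(C)C
Why: Stannylcupration of an alk-2-ynoate under equilibrating conditions, where the first-formed syn adduct should isomerise at −48 °C through the copper allenoate so that protonation gives the Z-stannane with tin cis to the ester carbonyl, the geometry that later places C4 cis to C1.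

**Step 10**
Reactants: 15 but-3-yn-1-ol
Product: 16 but-3-yn-1-yl N,N-diisopropylcarbamate
Conditions: i-Pr2NCOCl, Et3N, CH2Cl2, reflux
Reagents that add atoms: N,N-diisopropylcarbamoyl chloride CC(C)N(C(C)C)C(=O)Cl
Why: Carbamoylation of a primary alcohol, which installs the directing and leaving group needed for the later lithiation–borylation.

**Step 11**
Reactants: 16 but-3-yn-1-yl N,N-diisopropylcarbamate
Product: 18 5-hydroxypent-3-yn-1-yl N,N-diisopropylcarbamate, via lithium acetylide 17 (not isolated)
Conditions: n-BuLi, THF, −78 °C; (CH2O)n, −78 °C → rt; H2O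
Reagents that add atoms: paraformaldehyde (as formaldehyde) C=O
Why: Hydroxymethylation of a lithium acetylide, n-BuLi removing only the acetylenic proton because α-lithiation of the carbamate needs s-BuLi and a diamine.

**Step 12**
Reactants: 18 5-hydroxypent-3-yn-1-yl N,N-diisopropylcarbamate
Product: 19 (E)-5-hydroxypent-3-en-1-yl N,N-diisopropylcarbamate
Conditions: NaAlH2(OCH2CH2OMe)2, THF, 0 °C; aq work-up
Reagents that add atoms: none
Why: Alkoxide-directed trans-hydroalumination of a propargylic alcohol followed by protonolysis, which should give only the E-alkene (C5=C6), while the hindered diisopropylcarbamate, cleaved by hydride only under forcing conditions, should survive at 0 °C.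

**Step 13**
Reactants: 19 (E)-5-hydroxypent-3-en-1-yl N,N-diisopropylcarbamate
Product: 20 (E)-5-(tert-butyldimethylsilyloxy)pent-3-en-1-yl N,N-diisopropylcarbamate
Conditions: TBSCl, imidazole, CH2Cl2, rt
Reagents that add atoms: TBSCl CC(C)(C)[Si](C)(C)Cl
Why: Standard silylation of a primary allylic alcohol, giving an ether that has no acidic proton and is a poor leaving group for the organolithium step.

**Step 14**
Reactants: 20 (E)-5-(tert-butyldimethylsilyloxy)pent-3-en-1-yl N,N-diisopropylcarbamate; 21 isopropenylboronic acid pinacol ester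
Product: 24 tert-butyldimethylsilyl ether of (2E,5R)-6-methyl-5-(4,4,5,5-tetramethyl-1,3,2-dioxaborolan-2-yl)hepta-2,6-dien-1-ol, via lithiated carbamate 22 (not isolated), via lithium boronate complex 23 (not isolated)
Conditions: s-BuLi, (−)-sparteine, Et2O, −78 °C, 5 h; 21, −78 °C, 1 h; MgBr2·OEt2, −78 °C → reflux; H2O
Reagents that add atoms: none
Why: Lithiation–borylation, in which s-BuLi/(−)-sparteine should remove the pro-S hydrogen next to the carbamate oxygen, 21 should trap the configurationally stable (S)-organolithium with retention, and the 1,2-metallate shift of the isopropenyl group with inversion should give the (R)-allylboronate, a reaction type known for this class of α-alkyl-β-methallyl pinacol boronates.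

**Step 15**
Reactants: 24 silyl ether allylboronate
Product: 25 (2E,5R)-6-methyl-5-(4,4,5,5-tetramethyl-1,3,2-dioxaborolan-2-yl)hepta-2,6-dien-1-ol
Conditions: camphorsulfonic acid (10 mol %), MeOH/CH2Cl2, 0 °C
Reagents that add atoms: none
Why: Acid-catalysed methanolysis of a primary allylic TBS ether, mild enough that the pinacol allylboronate should neither exchange its diol nor protodeboronate.

**Step 16**
Reactants: 25 allylic alcohol allylboronate
Product: 26 2-[(3R,5E)-7-chloro-2-methylhepta-1,5-dien-3-yl]-4,4,5,5-tetramethyl-1,3,2-dioxaborolane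
Conditions: PPh3, CCl4, CH2Cl2, rt
Reagents that add atoms: tetrachloromethane ClC(Cl)(Cl)Cl
Why: Appel chlorination, a neutral SN2 displacement at the primary allylic carbon that should proceed without transposition and without touching the C–B bond.

**Step 17**
Reactants: 14 (Z)-alkenylstannane ester; 26 allylic chloride allylboronate
Product: 27 (3S,5S)-5-(tert-butyldimethylsilyloxy)-1-(triethylsilyloxy)tetradecan-3-yl (2E,5E,8R)-3-[2-(tert-butyldimethylsilyloxy)ethyl]-9-methyl-8-(4,4,5,5-tetramethyl-1,3,2-dioxaborolan-2-yl)deca-2,5,9-trienoate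
Conditions: Pd2(dba)3 (5 mol %), AsPh3 (20 mol %), LiCl, NMP, rt → 40 °C
Reagents that add atoms: none
Why: Stille coupling of an alkenylstannane with an allylic chloride, which should join C3 to the unhindered terminus of the π-allylpalladium unit with retention of both alkene geometries and, being free of base or alkoxide, should leave the pinacol allylboronate unable to transmetalate.

**Step 18**
Reactants: 27 seco TES ether
Product: 28 (3S,5S)-5-(tert-butyldimethylsilyloxy)-1-hydroxytetradecan-3-yl ester of the same (2E,5E,8R)-trienoic acid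
Conditions: PPTS (20 mol %), MeOH/CH2Cl2, 0 °C
Reagents that add atoms: none
Why: Selective acid-catalysed methanolysis of the primary TES ether, which is far more labile than the primary and secondary TBS ethers.

**Step 19**
Reactants: 28 seco alcohol
Product: 29 (3R,5S)-5-(tert-butyldimethylsilyloxy)-1-oxotetradecan-3-yl ester of the same (2E,5E,8R)-trienoic acid
Conditions: Dess–Martin periodinane, NaHCO3, CH2Cl2, 0 °C; short silica plug, used at once in dilute solution
Reagents that add atoms: none
Why: Dess–Martin oxidation, whose buffered, non-basic medium should avoid β-elimination of the C13 acyloxy group and should not oxidise the C–B bond.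

**Step 20**
Reactants: 29 seco aldehyde allylboronate
Product: 31 (2E,5E,8E,11S)-11-hydroxy-9-methyl-3-[2-(tert-butyldimethylsilyloxy)ethyl]-13-[(2S)-2-(tert-butyldimethylsilyloxy)undecyl]trideca-2,5,8-trien-13-olide (C13 as in the target), via O-boryl macrolactone 30 (not isolated)
Conditions: BF3·OEt2 (1 equiv, promoter, not consumed), 4 Å MS, CH2Cl2, −60 °C, 29 added by syringe pump over 10 h (final 2 mM); aq NaHCO3
Reagents that add atoms: none
Why: Proposed new method: BF3 binds a dioxaborolane oxygen of 29, the aldehyde oxygen coordinates to boron, and C10 attacks C11 through a six-membered chair array B–O–C11–C10–C9–C8 (Zimmerman–Traxler type) with allylic transposition, so that the C10–C11 bond, the C8=C9 alkene and the ring arise in one event while the C8–B centre is consumed. The closest known reaction types are the Lewis acid promoted E-selective allylboration of aldehydes with α-substituted allyl pinacol boronates, the intramolecular allylboration that closes five- to seven-membered rings, and the BF3-promoted SE2' closure of fourteen-membered rings from allylstannane aldehydes; what is new is the macrocyclic allylboration. The 14-membered lactone closes 14-exo-trig at the aldehyde carbon and endo with regard to the C9=C10 bond, the chair being fused into the forming ring across C8 and C11. C11 is set by chirality transfer: with the C12 and C7 chains both pseudoequatorial, the (8R)-boronate can present only the aldehyde face that gives 11S (11,13-syn), and the same arrangement makes C8=C9 E. The step needs E over Z, γ over α attack and ring closure over oligomerisation: the Lewis acid on the dioxaborolane oxygen penalises a pseudoaxial C7 chain and lets the reaction run at −60 °C, where the uncatalysed Z-selective pathway of 2-methyl-substituted pinacol reagents and the 1,3-shift of boron should be frozen, the closed array allows only γ attack, and slow addition together with the turn imposed by the C1/C4-cis C2=C3 bond and the planar C5=C6 and ester units favours the ring. The enoate, the silyl ethers and the skipped diene should not respond to BF3·OEt2 at this temperature.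

**Step 21**
Reactants: 31 bis-silylated macrolactone
Product: 32 (2E,5E,8E,11S,13R)-11-hydroxy-3-(2-hydroxyethyl)-13-[(2S)-2-hydroxyundecyl]-9-methyltrideca-2,5,8-trien-13-olide
Conditions: HF·pyridine, pyridine, THF, 0 °C → rt
Reagents that add atoms: none
Why: Fluoride-mediated desilylation in a weakly acidic, non-basic medium, which should remove both TBS groups without moving the skipped double bonds into conjugation or shifting the acyl group.

**Step 22**
Reactants: 32 macrolactone triol
Product: 34 (2E,5E,8E,11S,13R)-3-(carboxymethyl)-11-hydroxy-13-[(2S)-2-hydroxyundecyl]-9-methyltrideca-2,5,8-trien-13-olide (target), via macrolactone aldehyde 33 (not isolated)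
Conditions: TEMPO (20 mol %), PhI(OAc)2 (2.5 equiv), MeCN/aq pH 7 phosphate buffer, 0 °C → rt
Reagents that add atoms: water O
Why: TEMPO/PhI(OAc)2 oxidation, in which the hindered oxoammonium ion should oxidise the primary alcohol much faster than the two secondary ones and should carry the hydrate of aldehyde 33 on to the acid before the β,γ-double bond can migrate.

**Compound list**
1 | methyl 3-oxododecanoate | CCCCCCCCCC(=O)CC(=O)OC | starting material
2 | methyl (S)-3-hydroxydodecanoate | CCCCCCCCC[C@H](O)CC(=O)OC | intermediate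
3 | methyl (S)-3-(tert-butyldimethylsilyloxy)dodecanoate | CCCCCCCCC[C@H](O[Si](C)(C)C(C)(C)C)CC(=O)OC | intermediate
4 | (S)-3-(tert-butyldimethylsilyloxy)dodecanal | CCCCCCCCC[C@H](O[Si](C)(C)C(C)(C)C)CC=O | intermediate
5 | diisopinocampheylborinate of 6 | CCCCCCCCC[C@H](O[Si](C)(C)C(C)(C)C)C[C@@H](OB([C@@H]1C[C@@H]2C[C@H]([C@H]1C)C2(C)C)[C@@H]1C[C@@H]2C[C@H]([C@H]1C)C2(C)C)CC=C | intermediate
6 | (4S,6S)-6-(tert-butyldimethylsilyloxy)pentadec-1-en-4-ol | CCCCCCCCC[C@H](O[Si](C)(C)C(C)(C)C)C[C@@H](O)CC=C | intermediate
7 | (3R,5S)-5-(tert-butyldimethylsilyloxy)-3-hydroxytetradecanal | CCCCCCCCC[C@H](O[Si](C)(C)C(C)(C)C)C[C@@H](O)CC=O | intermediate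
8 | (3S,5S)-5-(tert-butyldimethylsilyloxy)tetradecane-1,3-diol | CCCCCCCCC[C@H](O[Si](C)(C)C(C)(C)C)C[C@@H](O)CCO | intermediate
9 | (3S,5S)-5-(tert-butyldimethylsilyloxy)-1-(triethylsilyloxy)tetradecan-3-ol | CCCCCCCCC[C@H](O[Si](C)(C)C(C)(C)C)C[C@@H](O)CCO[Si](CC)(CC)CC | intermediate
10 | tert-butyl(but-3-yn-1-yloxy)dimethylsilane | C#CCCO[Si](C)(C)C(C)(C)C | starting material
11 | lithium acetylide of 10 | [Li]C#CCCO[Si](C)(C)C(C)(C)C | intermediate
12 | 5-(tert-butyldimethylsilyloxy)pent-2-ynoic acid | OC(=O)C#CCCO[Si](C)(C)C(C)(C)C | intermediate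
13 | ynoate ester of 9 | CCCCCCCCC[C@H](O[Si](C)(C)C(C)(C)C)C[C@@H](OC(=O)C#CCCO[Si](C)(C)C(C)(C)C)CCO[Si](CC)(CC)CC | intermediate
14 | (Z)-3-(trimethylstannyl)enoate ester of 9 | CCCCCCCCC[C@H](O[Si](C)(C)C(C)(C)C)C[C@@H](OC(=O)/C=C(\[Sn](C)(C)C)CCO[Si](C)(C)C(C)(C)C)CCO[Si](CC)(CC)CC | intermediate
15 | but-3-yn-1-ol | C#CCCO | starting material
16 | but-3-yn-1-yl N,N-diisopropylcarbamate | C#CCCOC(=O)N(C(C)C)C(C)C | intermediate
17 | lithium acetylide of 16 | [Li]C#CCCOC(=O)N(C(C)C)C(C)C | intermediate
18 | 5-hydroxypent-3-yn-1-yl N,N-diisopropylcarbamate | OCC#CCCOC(=O)N(C(C)C)C(C)C | intermediate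
19 | (E)-5-hydroxypent-3-en-1-yl N,N-diisopropylcarbamate | OC/C=C/CCOC(=O)N(C(C)C)C(C)C | intermediate
20 | (E)-5-(tert-butyldimethylsilyloxy)pent-3-en-1-yl N,N-diisopropylcarbamate | CC(C)(C)[Si](C)(C)OC/C=C/CCOC(=O)N(C(C)C)C(C)C | intermediate
21 | isopropenylboronic acid pinacol ester | C=C(C)B1OC(C)(C)C(C)(C)O1 | starting material
22 | (S)-α-lithiated carbamate (sparteine complex) | [Li][C@H](OC(=O)N(C(C)C)C(C)C)C/C=C/CO[Si](C)(C)C(C)(C)C | intermediate
23 | lithium boronate complex of 22 and 21 | [Li+].C=C(C)[B-]1(OC(C)(C)C(C)(C)O1)[C@H](OC(=O)N(C(C)C)C(C)C)C/C=C/CO[Si](C)(C)C(C)(C)C | intermediate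
24 | (2E,5R)-allylboronate TBS ether | C=C(C)[C@H](B1OC(C)(C)C(C)(C)O1)C/C=C/CO[Si](C)(C)C(C)(C)C | intermediate
25 | (2E,5R)-6-methyl-5-(pinacolboryl)hepta-2,6-dien-1-ol | C=C(C)[C@H](B1OC(C)(C)C(C)(C)O1)C/C=C/CO | intermediate
26 | (3R,5E)-7-chloro-2-methylhepta-1,5-dien-3-yl pinacol boronate | C=C(C)[C@H](B1OC(C)(C)C(C)(C)O1)C/C=C/CCl | intermediate
27 | seco TES ether (2E,5E,8R) | CCCCCCCCC[C@H](O[Si](C)(C)C(C)(C)C)C[C@@H](OC(=O)/C=C(\C/C=C/C[C@@H](B1OC(C)(C)C(C)(C)O1)C(C)=C)CCO[Si](C)(C)C(C)(C)C)CCO[Si](CC)(CC)CC | intermediate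
28 | seco alcohol (2E,5E,8R) | CCCCCCCCC[C@H](O[Si](C)(C)C(C)(C)C)C[C@@H](OC(=O)/C=C(\C/C=C/C[C@@H](B1OC(C)(C)C(C)(C)O1)C(C)=C)CCO[Si](C)(C)C(C)(C)C)CCO | intermediate
29 | seco aldehyde (2E,5E,8R) | CCCCCCCCC[C@H](O[Si](C)(C)C(C)(C)C)C[C@@H](OC(=O)/C=C(\C/C=C/C[C@@H](B1OC(C)(C)C(C)(C)O1)C(C)=C)CCO[Si](C)(C)C(C)(C)C)CC=O | intermediate
30 | 11-O-pinacolboryl macrolactone | CCCCCCCCC[C@H](O[Si](C)(C)C(C)(C)C)C[C@@H]1C[C@@H](OB2OC(C)(C)C(C)(C)O2)C/C(C)=C/C/C=C/C/C(CCO[Si](C)(C)C(C)(C)C)=C\C(=O)O1 | intermediate
31 | bis-TBS macrolactone with free 11S-OH | CCCCCCCCC[C@H](O[Si](C)(C)C(C)(C)C)C[C@@H]1C[C@@H](O)C/C(C)=C/C/C=C/C/C(CCO[Si](C)(C)C(C)(C)C)=C\C(=O)O1 | intermediate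
32 | macrolactone triol | CCCCCCCCC[C@H](O)C[C@@H]1C[C@@H](O)C/C(C)=C/C/C=C/C/C(CCO)=C\C(=O)O1 | intermediate
33 | macrolactone aldehyde | CCCCCCCCC[C@H](O)C[C@@H]1C[C@@H](O)C/C(C)=C/C/C=C/C/C(CC=O)=C\C(=O)O1 | intermediate
34 | target acid | CCCCCCCCC[C@H](O)C[C@@H]1C[C@@H](O)C/C(C)=C/C/C=C/C/C(CC(=O)O)=C\C(=O)O1 | target

**Total steps:** 22. **Longest linear sequence:** 14 (steps 1–6, 8, 9, 17–22).

**Steps most likely to fail**

Step 20. At high dilution the ring closure may be too slow, so that intermolecular addition or the 1,3-shift of boron takes over. Leakage through the chair with a pseudoaxial C7 chain would erode the alkene geometry and the C11 configuration together.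
- In the fallback the C10–C11 bond is made between two molecules at normal concentration. It uses the borinic ester variant of the allylboration, which is known to turn α-substituted 2-methylallyl pinacol boronates E-selective. The ring is then closed at C3–C4 by a Stille macrocyclisation.
- The fallback sets out from 14 and 26. PPTS in MeOH on 14 should give the primary alcohol F1, and Dess–Martin oxidation should give the aldehyde F2.
- Compound 26 with n-BuLi (1 equiv, THF, −78 °C, where attack at boron is faster than at the allylic chloride) should give the lithium butylboronate complex F3. Addition of (CF3CO)2O should then give the B-butyl borinic ester F4.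
- F4 should add to F2 at −78 °C through the same chair to give the O-borinate adduct F5, and hydrolytic work-up should give the (8E,11S)-homoallylic alcohol F6.
- Pd2(dba)3/AsPh3 in NMP under high dilution should join the stannane and chloride ends of F6. The fallback comes back to the route at 31.

Step 17. Transmetalation of the hindered, electron-poor stannane may be slow, so that decay of the π-allylpalladium species or of the allylboronate takes over.
- The fallback replaces tin by a more nucleophilic zinc reagent in a Negishi coupling, and it sets out from 14.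
- I2 in CH2Cl2 at 0 °C should give, with retention, the (Z)-3-iodoenoate F7.
- i-PrMgCl·LiCl at −40 °C should give the ester-chelated alkenylmagnesium chloride F8, and ZnCl2 should give the alkenylzinc chloride F9.
- F9 should couple with 26 under Pd(PPh3)4 in THF. The fallback comes back to the route at 27.

Step 14. During the long lithiation, deprotonation at the allylic positions or loss of the carbamate by elimination may compete.
- The fallback runs the lithiation–borylation on a simpler carbamate without the allylic ether and adds C4–C5 afterwards by cross metathesis. It sets out from 21 and commercial but-3-en-1-ol.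
- Carbamoylation should give but-3-en-1-yl N,N-diisopropylcarbamate F10, and s-BuLi/(−)-sparteine should give the lithiated carbamate F11.
- Compound 21 should give the lithium boronate complex F12, and warming with MgBr2·OEt2 should give the (R)-dienylboronate F13.
- Cross metathesis of the monosubstituted alkene of F13 with (Z)-1,4-dichlorobut-2-ene and the second-generation Hoveyda–Grubbs catalyst, followed by removal of any Z isomer, should come back to the route at 26.

**Further compounds**
F1 | step 20 | primary alcohol from 14 | CCCCCCCCC[C@H](O[Si](C)(C)C(C)(C)C)C[C@@H](OC(=O)/C=C(\[Sn](C)(C)C)CCO[Si](C)(C)C(C)(C)C)CCO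
F2 | step 20 | aldehyde from F1 | CCCCCCCCC[C@H](O[Si](C)(C)C(C)(C)C)C[C@@H](OC(=O)/C=C(\[Sn](C)(C)C)CCO[Si](C)(C)C(C)(C)C)CC=O
F3 | step 20 | lithium butylboronate complex of 26 | [Li+].C=C(C)[C@H]([B-]1(CCCC)OC(C)(C)C(C)(C)O1)C/C=C/CCl
F4 | step 20 | B-butyl borinic ester from 26 | C=C(C)[C@H](B(CCCC)OC(C)(C)C(C)(C)OC(=O)C(F)(F)F)C/C=C/CCl
F5 | step 20 | O-borinate adduct of F2 and F4 | CCCCCCCCC[C@H](O[Si](C)(C)C(C)(C)C)C[C@@H](OC(=O)/C=C(\[Sn](C)(C)C)CCO[Si](C)(C)C(C)(C)C)C[C@@H](OB(CCCC)OC(C)(C)C(C)(C)OC(=O)C(F)(F)F)C/C(C)=C/C/C=C/CCl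
F6 | step 20 | (8E,11S)-homoallylic alcohol with stannane and chloride ends | CCCCCCCCC[C@H](O[Si](C)(C)C(C)(C)C)C[C@@H](OC(=O)/C=C(\[Sn](C)(C)C)CCO[Si](C)(C)C(C)(C)C)C[C@@H](O)C/C(C)=C/C/C=C/CCl
F7 | step 17 | (Z)-3-iodoenoate ester of 9 | CCCCCCCCC[C@H](O[Si](C)(C)C(C)(C)C)C[C@@H](OC(=O)/C=C(\I)CCO[Si](C)(C)C(C)(C)C)CCO[Si](CC)(CC)CC
F8 | step 17 | alkenylmagnesium chloride from F7 | CCCCCCCCC[C@H](O[Si](C)(C)C(C)(C)C)C[C@@H](OC(=O)/C=C(\[Mg]Cl)CCO[Si](C)(C)C(C)(C)C)CCO[Si](CC)(CC)CC
F9 | step 17 | alkenylzinc chloride from F8 | CCCCCCCCC[C@H](O[Si](C)(C)C(C)(C)C)C[C@@H](OC(=O)/C=C(\[Zn]Cl)CCO[Si](C)(C)C(C)(C)C)CCO[Si](CC)(CC)CC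
F10 | step 14 | but-3-en-1-yl N,N-diisopropylcarbamate | C=CCCOC(=O)N(C(C)C)C(C)C
F11 | step 14 | (S)-lithiated carbamate from F10 | [Li][C@H](OC(=O)N(C(C)C)C(C)C)CC=C
F12 | step 14 | lithium boronate complex of F11 and 21 | [Li+].C=C(C)[B-]1(OC(C)(C)C(C)(C)O1)[C@H](OC(=O)N(C(C)C)C(C)C)CC=C
F13 | step 14 | (R)-2-methylhexa-1,5-dien-3-yl pinacol boronate | C=C(C)[C@H](B1OC(C)(C)C(C)(C)O1)CC=C
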